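Fix the reagent charge before anything else: it gives the top of the bis adduct these flasks can make.

| flask | substrate | reagent | temperature | remark | time |
|---|---|---|---|---|---|
| green | 0.22 M | 1.2 equiv | 55 °C | run made earlier |  |
| zeta | 0.11 M | 1.20 equiv | 55 °C |  | 25 h |
| delta | 0.11 M | 1.20 equiv | 25 °C |  | 25 h |
| eta | 0.11 M | 1.20 equiv | 40 °C |  | 25 h |
| beta | 0.11 M | 1.20 equiv |  | at 55 °C until 8.0 h, from then on at 25 °C | 25 h |

- green (time / h: bis adduct / %): 0.417: 38.2; 1.33: 36.3; 2.50: 33.1; 4.00: 32.7; 5.00: 33.2

(each reading ± 0.3 percentage points)

- the numbers in the tables scatter by 0.3 percentage points (one standard deviation)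
- the earlier runs do not show what temperature does; that part of a forecast is a guess

- the flask with the highest amount of bis adduct, in percent of the substrate charged ("all alike" if they lie within 1.5 percentage points) (zeta / delta / eta / beta / all alike)
- final bis adduct, as a percentage of the substrate charged, in zeta
- final bis adduct, as a percentage of the substrate charged, in delta
- final bis adduct, as a percentage of the substrate charged, in eta
- final bis adduct, as a percentage of the substrate charged, in beta

A bis adduct takes up two reagents, so the bench rule is to divide the equivalents by 2. With 1.20 equiv that gives 60.0% of the substrate charged; call this the reagent ceiling, the most substrate that can carry two reagents. The same ceiling holds for zeta, delta, eta and beta, which are each charged 1.20 equiv, and for the green run with its 1.2 equiv.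

The rule has a border, found from the ratio of the equivalents to 2. Below one, reagent is the limiting reagent and the ceiling applies; at 0.600 these flasks lie on that side. Above one, substrate is the limit and the ceiling stays at 100%.

The rule also gives a top, not a level. The last green reading, 33.2%, is 0.553 of the ceiling, and the green readings of bis adduct lie 5 percentage points lower at the last than at the first. So my own reckoning commits to a top of 60.0% for these flasks and to no single number, and the effect of temperature stays a guess.

The forecast is a different reckoning, with its own numbers: 32% for zeta, 36% for delta, 32.5% for eta and 32.5% for beta, with delta highest. Of the cold flask it says “delta probably keeps some of the kinetic excess”.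

    substrate + reagent → first product (k = 2.40 L mol⁻¹ h⁻¹, Ea = 57.0 kJ mol⁻¹)
    reagent + first product → bis adduct (k = 5.90 L mol⁻¹ h⁻¹, Ea = 68.0 kJ mol⁻¹)
    bis adduct ⇌ isomer of the product (K = 0.360, k = 0.0120 h⁻¹, Ea = 109 kJ mol⁻¹, ΔH = 16.0 kJ mol⁻¹)
    substrate → decomposition product (k = 3.60 × 10⁻⁴ h⁻¹, Ea = 101 kJ mol⁻¹)
    (constants at 25 °C)

The flasks give 32.8% in zeta, 42.9% in delta, 35.5% in eta and 36.6% in beta, so delta is highest, and stands 6.9 points above the forecast. Delta's bis adduct and isomer of the product together make 51.0%, less than the ceiling of 60.0%. The neighbour of beta charged with 4.80 equiv lies past the border, at a ratio of 2.40, so its ceiling is 100%, and two reagents per substrate leave 58.3% of its reagent. That neighbour ends with bis adduct 67.4% and isomer of the product 32.4%, together 99.8%, and 58.4% of its reagent left.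

Readings and results are simulated with made-up constants.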